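The cyclohexene is disconnected at its C=C bond. The =CH carbon and the carbon bearing CH2OBz are the only ring carbons without oxygen, and the four oxygenated ring carbons between them show the cis,trans,cis pattern of C2–C5 of D-mannitol. Both olefinic carbons are therefore made the α-carbons of a seven-membered cyclic sulfone: a 1,6-thioanhydro-D-mannitol S,S-dioxide that already carries the extra CH2O carbon on one α-position. A Ramberg–Bäcklund reaction extrudes SO2, contracts the thiepane to the carbocycle and places the trisubstituted alkene regiospecifically in one operation, with no stereocentre touched. A regioselective stannylene dibenzoylation ends the route.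

Key step: step 7

Remarks (assumptions):
- Locants C1–C6 are those of D-mannitol in every compound; C7 is the carbon added in step 4. In the carbocycles C1 and C6 are the olefinic carbons.
- 3,4-O-Isopropylidene-D-mannitol (1) is taken as commercially available.
- C1 of 7–9 and the sulfur-bearing carbons of 10 and 11 form without stereocontrol and are drawn without descriptor; both epimers converge because C1 and C6 become sp2 in step 7.

Step 1
Reactants: 1 3,4-O-isopropylidene-D-mannitol
Product: 2 1,2:5,6-dianhydro-3,4-O-isopropylidene-D-mannitol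
Conditions: PPh3 (2.4 equiv), DIAD (2.4 equiv), THF, 0 °C → reflux
Reagents that add atoms: none
Why: Double Mitsunobu cyclodehydration; each primary hydroxyl is activated as the oxyphosphonium ion and displaced by the neighbouring secondary oxygen, so C2 and C5 keep their configuration.

Step 2
Reactants: 2 1,2:5,6-dianhydro-3,4-O-isopropylidene-D-mannitol
Product: 4 1,6-thioanhydro-3,4-O-isopropylidene-D-mannitol, via epoxy thiol 3 (not isolated)
Conditions: Na2S·9H2O (1.1 equiv), EtOH/H2O, high dilution, rt → 60 °C
Reagents that add atoms: sodium sulfide, [Na+].[Na+].[S-2]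
Why: Double SN2 epoxide opening at the two CH2 termini; the second closure should be 7-endo-tet at C6 because the trans-fused acetonide on C3/C4 disfavours the 6-exo attack at C5, and no stereocentre is touched.

Step 3
Reactants: 4 1,6-thioanhydro-3,4-O-isopropylidene-D-mannitol
Product: 6 1,6-thioanhydro-3,4-O-isopropylidene-D-mannitol S,S-dioxide, via sulfoxide 5 (not isolated)
Conditions: mCPBA (2.3 equiv), NaHCO3, CH2Cl2, 0 °C → rt
Reagents that add atoms: mCPBA, OOC(=O)c1cccc(Cl)c1
Why: Sulfide-to-sulfone oxidation; the bicarbonate buffer protects the acetonide, and the C2-symmetric product has two equivalent α-methylene groups.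

Step 4
Reactants: 6 1,6-thioanhydro-3,4-O-isopropylidene-D-mannitol S,S-dioxide
Product: 7 1-C-(hydroxymethyl)-1,6-thioanhydro-3,4-O-isopropylidene-D-mannitol S,S-dioxide (C1 epimers)
Conditions: n-BuLi (3.1 equiv), THF, −78 °C; HCHO (gas, from paraformaldehyde), −78 → −40 °C; aq NH4Cl
Reagents that add atoms: formaldehyde, C=O
Why: Aldol-type addition of an α-sulfonyl carbanion to formaldehyde; the two lithium alkoxides at O2 and O5 cannot leave, which should suppress E1cB, and C2 symmetry makes attack at either α-carbon give the same constitution (the new C1 centre is uncontrolled and later destroyed).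

Step 5
Reactants: 7 1-C-(hydroxymethyl)-1,6-thioanhydro-3,4-O-isopropylidene-D-mannitol S,S-dioxide
Product: 8 1-C-(hydroxymethyl)-1,6-thioanhydro-2,7:3,4-di-O-isopropylidene-D-mannitol S,S-dioxide
Conditions: 2-methoxypropene (1.5 equiv), PPTS (cat.), CH2Cl2, 0 °C; MeOH quench
Reagents that add atoms: 2-methoxypropene, COC(C)=C
Why: Kinetic isopropylidene acetal formation on the only 1,3-diol (O7/O2, six-membered dioxane); O5–H has no free partner, the trans-acetonide should survive these kinetic conditions, and the methanol quench cleaves any acyclic mixed ketal at O5.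

Step 6
Reactants: 8 1-C-(hydroxymethyl)-1,6-thioanhydro-2,7:3,4-di-O-isopropylidene-D-mannitol S,S-dioxide
Product: 9 1-C-(hydroxymethyl)-1,6-thioanhydro-2,7:3,4-di-O-isopropylidene-5-O-methyl-D-mannitol S,S-dioxide
Conditions: MeOTf, 2,6-di-tert-butyl-4-methylpyridine, CH2Cl2, 0 °C → rt
Reagents that add atoms: methyl triflate, COS(=O)(=O)C(F)(F)F
Why: O-Methylation of the single free hydroxyl under non-basic conditions, so that neither retro-aldol nor E1cB can start at the β-oxy sulfone; only the O–H bond changes, so C5 keeps its configuration.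

Step 7
Reactants: 9 1-C-(hydroxymethyl)-1,6-thioanhydro-2,7:3,4-di-O-isopropylidene-5-O-methyl-D-mannitol S,S-dioxide
Product: 12 bis-acetonide of (1R,2R,3S,4R)-6-(hydroxymethyl)-4-methoxycyclohex-5-ene-1,2,3-triol (1,3-dioxane on O1/CH2O and trans-dioxolane on O2/O3), via α-bromo sulfone 10 (not isolated), via episulfone 11 (not isolated)
Conditions: KOH/Al2O3, CBr2F2, t-BuOH/CH2Cl2, 0 °C → rt
Reagents that add atoms: none
Why: Ramberg–Bäcklund reaction under Meyers–Chan conditions: an α-sulfonyl carbanion is brominated by halophilic attack on CBr2F2 (10), the α′-carbanion displaces bromide in a 1,3-elimination to the episulfone 11, and cheletropic loss of SO2 leaves the C1=C6 double bond, so the seven-membered thiepane dioxide contracts to the six-membered carbocycle. The closest known reaction type is the Ramberg–Bäcklund ring contraction of hexitol-derived thiepane S,S-dioxides to conduritol-type cyclohexenes. The only ring closed is the thiirane dioxide, in a 3-exo-tet mode, and this same C1–C6 bond completes the cyclohexane ring before SO2 leaves. No stereocentre is created: C2–C5 come unchanged from D-mannitol because they are β to sulfur and not acidic, and the ring allows only the cis alkene. The step needs the 1,3-elimination to outrun E1cB loss of a β-oxygen and over-bromination; every β-oxygen is an ether or ketal (poor leaving groups, no acyl groups), and bromide on the adjacent α-carbon offers each carbanion a far better leaving group. The position of the trisubstituted alkene is fixed by construction, since SO2 extrusion can only join the two α-carbons, one of which already carries C7.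

Step 8
Reactants: 12 bis-acetonide of (1R,2R,3S,4R)-6-(hydroxymethyl)-4-methoxycyclohex-5-ene-1,2,3-triol
Product: 13 (1R,2R,3S,4R)-6-(hydroxymethyl)-4-methoxycyclohex-5-ene-1,2,3-triol
Conditions: AcOH/H2O (4:1), 45 °C
Reagents that add atoms: none
Why: Acid hydrolysis of both acetals (the strained trans-dioxolane and the allylic 1,3-dioxane are both labile); the mild acid should not ionise the allylic C–O bonds, and no C–O bond at a stereocentre is broken.

Step 9
Reactants: 13 (1R,2R,3S,4R)-6-(hydroxymethyl)-4-methoxycyclohex-5-ene-1,2,3-triol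
Product: 15 [(3R,4R,5R,6R)-5-(benzoyloxy)-4,6-dihydroxy-3-methoxycyclohex-1-en-1-yl]methyl benzoate, via stannylene acetal 14 (not isolated)
Conditions: Bu2SnO (1.1 equiv), MeOH, reflux; evaporate; BzCl (2.1 equiv), toluene, 0 °C → rt
Reagents that add atoms: benzoyl chloride, O=C(Cl)c1ccccc1
Why: Stannylene-mediated regioselective acylation: the cis-2,3-diol forms the five-membered stannylene, which is acylated at the equatorial O3; the remaining O2–Sn bond should pass tin to the 1,3-related primary O7, which takes the second benzoyl, the same pattern as the 3,6-di-O-benzoylation of methyl α-galactopyranoside, of which 13 is the carbocyclic analogue.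

Compound list
1 | 3,4-O-isopropylidene-D-mannitol | OC[C@@H](O)[C@@H](OC1(C)C)[C@H](O1)[C@H](O)CO | starting material
2 | 1,2:5,6-dianhydro-3,4-O-isopropylidene-D-mannitol | C1O[C@H]1[C@@H](OC2(C)C)[C@H](O2)[C@H]3CO3 | intermediate
3 | 5,6-anhydro-3,4-O-isopropylidene-1-thio-D-mannitol (epoxy thiol, present as thiolate; not isolated) | SC[C@@H](O)[C@@H](OC1(C)C)[C@H](O1)[C@H]2CO2 | intermediate
4 | 1,6-thioanhydro-3,4-O-isopropylidene-D-mannitol (thiepane; S joins C1 and C6, OH at C2 and C5, trans-acetonide at C3/C4) | S1C[C@@H](O)[C@@H](OC2(C)C)[C@H](O2)[C@H](O)C1 | intermediate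
5 | 1,6-thioanhydro-3,4-O-isopropylidene-D-mannitol S-oxide (not isolated) | O=S1C[C@@H](O)[C@@H](OC2(C)C)[C@H](O2)[C@H](O)C1 | intermediate
6 | 1,6-thioanhydro-3,4-O-isopropylidene-D-mannitol S,S-dioxide | O=S1(=O)C[C@@H](O)[C@@H](OC2(C)C)[C@H](O2)[C@H](O)C1 | intermediate
7 | 1-C-(hydroxymethyl)-1,6-thioanhydro-3,4-O-isopropylidene-D-mannitol S,S-dioxide (C1 epimers) | O=S1(=O)C(CO)[C@@H](O)[C@@H](OC2(C)C)[C@H](O2)[C@H](O)C1 | intermediate
8 | 1-C-(hydroxymethyl)-1,6-thioanhydro-2,7:3,4-di-O-isopropylidene-D-mannitol S,S-dioxide (free 5-OH; C1 epimers) | O=S1(=O)C2COC(C)(C)O[C@H]2[C@@H](OC3(C)C)[C@H](O3)[C@H](O)C1 | intermediate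
9 | 5-O-methyl ether of 8 | O=S1(=O)C2COC(C)(C)O[C@H]2[C@@H](OC3(C)C)[C@H](O3)[C@H](OC)C1 | intermediate
10 | 6-bromo derivative of 9 (α-bromo sulfone, drawn for bromination at C6; not isolated) | O=S1(=O)C2COC(C)(C)O[C@H]2[C@@H](OC3(C)C)[C@H](O3)[C@H](OC)C1Br | intermediate
11 | episulfone: thiirane 1,1-dioxide fused across C1–C6 of the protected cyclohexane (not isolated) | O=S1(=O)C2[C@@H](OC)[C@H]3OC(C)(C)O[C@@H]3[C@@H]4OC(C)(C)OCC124 | intermediate
12 | bis-acetonide of (1R,2R,3S,4R)-6-(hydroxymethyl)-4-methoxycyclohex-5-ene-1,2,3-triol (2,7:3,4-di-O-isopropylidene, 5-O-methyl in mannitol locants) | CO[C@@H]1C=C2COC(C)(C)O[C@H]2[C@H]3OC(C)(C)O[C@@H]31 | intermediate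
13 | (1R,2R,3S,4R)-6-(hydroxymethyl)-4-methoxycyclohex-5-ene-1,2,3-triol | CO[C@@H]1C=C(CO)[C@@H](O)[C@@H](O)[C@@H]1O | intermediate
14 | 2,3-O-dibutylstannylene acetal of 13 (mannitol locants; not isolated) | CO[C@@H]1C=C(CO)[C@H]2O[Sn](CCCC)(CCCC)O[C@H]2[C@@H]1O | intermediate
15 | [(3R,4R,5R,6R)-5-(benzoyloxy)-4,6-dihydroxy-3-methoxycyclohex-1-en-1-yl]methyl benzoate | CO[C@@H]1C=C(COC(=O)c2ccccc2)[C@@H](O)[C@@H](OC(=O)c2ccccc2)[C@@H]1O | target

Total step count: 9
Longest linear sequence: 9 steps

Steps most likely to fail

Step 7 (ring contraction). In-situ bromination may run on to double bromination at the C6 methylene, or a β-oxygen may be lost by E1cB before the hindered C1–H is removed and the episulfone closes. The fallback separates halogenation from ring contraction. It sets out from 9, which would be deprotonated at its only α-methylene with n-BuLi (1.05 equiv, THF, −78 °C) and chlorinated with hexachloroethane to the isolated 6-chloro sulfone F1. Brief treatment of F1 with t-BuOK in THF (−20 → 0 °C) should then give the 1,3-elimination and SO2 loss under aprotic, stoichiometric control and return to the route at 12.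

Step 4 (hydroxymethylation). The trilithiated species may aggregate or stay insoluble, so that metalation is incomplete or a second hydroxymethyl group is added. The fallback replaces the unprotected polyanion by a protected monoanion. It sets out from 6, whose two hydroxyls would be silylated (TBSOTf, 2,6-lutidine, CH2Cl2) to the bis-TBS ether F2. F2 would be lithiated with one equivalent of n-BuLi (THF, −78 °C) and quenched with formaldehyde to the hydroxymethyl sulfone F3. Desilylation of F3 with HF·pyridine in THF/pyridine rejoins the route at 7.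

Step 9 (dibenzoylation). Discrimination between the two equatorial hydroxyls O3 and O4 may be insufficient, or the benzoyl group may migrate to O2 or O4 during work-up. The fallback uses two separate acylations with a different recognition element. It sets out from 13, whose primary hydroxyl alone would be benzoylated (BzCl 1.05 equiv, 2,4,6-collidine, CH2Cl2, −40 °C) to the 7-O-monobenzoate F4. A diarylborinic acid catalyst (2-aminoethyl diphenylborinate 10 mol %, BzCl, iPr2NEt, MeCN, rt) should then bind the cis-2,3-diol of F4 as a tetracoordinate borinate and acylate its equatorial O3, arriving at 15.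

Further compounds
F1 | step 7 | 6-chloro derivative of 9 (α-chloro sulfone) | O=S1(=O)C2COC(C)(C)O[C@H]2[C@@H](OC3(C)C)[C@H](O3)[C@H](OC)C1Cl
F2 | step 4 | 2,5-bis-O-(tert-butyldimethylsilyl) ether of 6 | O=S1(=O)C[C@@H](O[Si](C)(C)C(C)(C)C)[C@@H](OC2(C)C)[C@H](O2)[C@H](O[Si](C)(C)C(C)(C)C)C1
F3 | step 4 | 2,5-bis-O-(tert-butyldimethylsilyl) ether of 7 (C1 epimers) | O=S1(=O)C(CO)[C@@H](O[Si](C)(C)C(C)(C)C)[C@@H](OC2(C)C)[C@H](O2)[C@H](O[Si](C)(C)C(C)(C)C)C1
F4 | step 9 | 7-O-monobenzoate of 13 | CO[C@@H]1C=C(COC(=O)c2ccccc2)[C@@H](O)[C@@H](O)[C@@H]1O
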